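A direct plan would make the 2,5-cis-tetrahydrofuran first, as diol A1 from (R)-linalool by asymmetric epoxidation and 5-exo opening, and would attach a cyclohexanone to it by conjugate addition. It would then create quaternary C12 by C-methylation of a 2-formyl ketone to give the formyl methyl ketone A2, would close the 14-membered ring by chromium-mediated addition of the alkenyl iodide to that formyl group, and would only then expand the bridged cyclohexanone A3 to the seven-membered lactone by Baeyer–Villiger oxidation.
Its weakest steps would be three. In the methylation, O-alkylation would compete and only a remote 1,4-relation to C1 would steer the face. The ring closure onto the neopentyl formyl group of a β-keto aldehyde would be slow at high dilution and open to loss of the formyl group. The silylation, ketal and redox adjustments would add about a third of the steps and no complexity.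

The new route rests on the C4–O and C8–O bonds. The pattern C3–OH, oxygen bridge C4–O–C7, C8–OH of the tetrahydrofuran is exactly what two epoxides of a 1,5-diene give on transannular opening, so ring and four stereocentres (C3, C4, C7, C8) are read back to the (3E,7E)-diene of a 14-membered keto lactone 21. One acid-triggered cascade on its bis-epoxide, a copy of the likely biogenesis, then gives the target directly. The lactone is closed early by carboxylate opening of an epoxide at tertiary C12, C1 comes from an organocatalytic malonate addition and the carbocycle closes at C9–C10 by π-allyl alkylation, so enolate methylation, closure onto a formyl ketone and the silyl and ketal steps vanish.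

Key step: step 17

Remark on numbering: cembrane numbering of the target is used. C1–C14 are the ring carbons (C1 carries the lactone side chain, C3 the secondary hydroxyl, C4 and C7 the ether bridge, C8 the tertiary hydroxyl, C11 the ketone, C12 the lactone oxygen); C15, C16 and C17 are the α-carbon, carbonyl carbon and exocyclic methylene of the lactone.
Remark on the target: it is treated as the open 8-hydroxy-11-ketone of its SMILES; a reversible C8–O–C11 hemiketal would not change any step.

Step 1
Reactants: 1 geraniol
Product: 2 (2S,3S)-2,3-epoxygeraniol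
Conditions: Ti(OiPr)4 (5 mol %), L-(+)-diethyl tartrate (7 mol %), t-BuOOH, 4 Å MS, CH2Cl2, −20 °C
Reagents that add atoms: tert-butyl hydroperoxide, CC(C)(C)OO
Why: In the Sharpless asymmetric epoxidation the allylic alcohol binds the titanium tartrate complex, so only the 2,3-alkene reacts, and the L-(+)-tartrate ligand should deliver oxygen to the face that gives the (2S,3S)-epoxide, which fixes C11 (S) and C12 (S) under reagent control.

Step 2
Reactants: 2 (2S,3S)-2,3-epoxygeraniol
Product: 3 epoxygeranyl acetate
Conditions: Ac2O, Et3N, DMAP (cat.), CH2Cl2, 0 °C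
Reagents that add atoms: acetic anhydride, CC(=O)OC(C)=O
Why: Acetylation of the primary alcohol (acyl transfer with nucleophilic catalysis) masks the C10 hydroxyl through the aldehyde and vinyl ether chemistry, and the ester falls off without an extra step in the saponification of step 9.

Step 3
Reactants: 3 epoxygeranyl acetate
Product: 4 (E)-enal with C1=C2 and the C3 aldehyde
Conditions: (E)-but-2-enal (5 equiv), second-generation Hoveyda–Grubbs catalyst (5 mol %), CH2Cl2, 40 °C
Reagents that add atoms: (E)-but-2-enal, C/C=C/C=O
Why: Olefin cross-metathesis of the only alkene, a trisubstituted isopropylidene group, with an excess of the enal exchanges the CMe2 terminus for CH–CHO and should give the conjugated (E)-enal as the thermodynamic isomer, the epoxy acetate being inert to the ruthenium carbene.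

Step 4
Reactants: 4 (E)-enal; 5 dimethyl malonate
Product: 6 Michael adduct aldehyde (C1 R)
Conditions: (S)-2-{bis[3,5-bis(trifluoromethyl)phenyl](trimethylsilyloxy)methyl}pyrrolidine (10 mol %), EtOH, 0 °C
Reagents that add atoms: none
Why: In this organocatalytic Michael addition (iminium activation by a diarylprolinol silyl ether) the malonate adds to the β-carbon of the s-trans (E)-iminium ion on the face away from the bulky diaryl(silyloxy)methyl group of the (S)-catalyst, which should set C1 as R by catalyst control irrespective of the distant epoxide.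

Step 5
Reactants: 6 Michael adduct aldehyde
Product: 7 C3 allylic alcohol (both C3 epimers)
Conditions: 2-bromopropene, CrCl2 (4 equiv), NiCl2 (2 mol %), DMF, rt
Reagents that add atoms: 2-bromopropene, CC(Br)=C
Why: In the Nozaki–Hiyama–Kishi addition the alkenylchromium species formed through nickel catalysis adds only to the aldehyde and is not basic, so the acidic malonate C–H, the esters and the epoxide stay untouched, and the C3 carbinol may form as both epimers because C3 becomes sp2 in step 6.

Step 6
Reactants: 7 C3 allylic alcohol
Product: 9 C7 aldehyde with the (E)-C3=C4 alkene, via allyl vinyl ether 8 (not isolated)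
Conditions: n-BuOCH=CH2 (excess), Pd(OCOCF3)2 (2 mol %), 4,7-diphenyl-1,10-phenanthroline (2 mol %), Et3N, 75 °C; then PhMe, 140 °C (sealed tube)
Reagents that add atoms: butyl vinyl ether, C=COCCCC
Why: Palladium-catalysed transfer vinylation followed by Claisen rearrangement (a [3,3]-sigmatropic shift through a chair transition state with the C2 chain equatorial) forms the C5–C6 bond, erases the C3 carbinol and should give the (E)-trisubstituted C3=C4 alkene, as in the classical terpenoid chain extension.

Step 7
Reactants: 9 C7 aldehyde
Product: 10 (E,E)-dienal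
Conditions: Ph3P=C(CH3)CHO, PhMe, 100 °C
Reagents that add atoms: 2-(triphenyl-λ5-phosphanylidene)propanal, CC(C=O)=P(c1ccccc1)(c1ccccc1)c1ccccc1
Why: The Wittig olefination with a stabilised α-methyl ylide reacts only with the aldehyde and should give the (E)-2-methyl-2-enal, which sets the C7=C8 geometry and adds C8, C9 and the C8 methyl group.

Step 8
Reactants: 10 (E,E)-dienal
Product: 11 (E,E)-dienol (C9–OH)
Conditions: NaBH4, CeCl3·7H2O, MeOH, −40 °C
Reagents that add atoms: none
Why: The Luche reduction (1,2-selective hydride delivery by the cerium-modified borohydride) converts the enal into the primary allylic alcohol without touching esters, epoxide or isolated alkenes.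

Step 9
Reactants: 11 (E,E)-dienol
Product: 13 ε-lactone acid with the C10,C11-diol (C12 R), via malonic diacid 12 (not isolated)
Conditions: LiOH, THF/H2O, 0 °C; 1 M HCl to pH 3, extraction; then Ti(OiPr)4 (1.5 equiv), CH2Cl2, 0 °C → rt
Reagents that add atoms: lithium hydroxide, [Li+].[OH-]
Why: Saponification frees the malonic acid and the epoxy alcohol, and the titanium alkoxide template of a 2,3-epoxy alcohol should then direct the tethered carboxylate to C12 (titanium-mediated opening at C3 of an epoxy alcohol by a carboxylic acid, 7-exo, the alternative being an eight-membered ring), so the lactone closes with inversion at the tertiary carbon (C12 becomes R) and no hindered tertiary alcohol has to be acylated.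

Step 10
Reactants: 13 ε-lactone acid
Product: 15 α-methylene lactone triol, via Mannich base 14 (not isolated)
Conditions: aq. CH2O (37 %), Et2NH, AcOH, NaOAc, THF, rt → 70 °C
Reagents that add atoms: formaldehyde, C=O
Why: In this decarboxylative Mannich methylenation the α-carboxy lactone condenses with the iminium ion from formaldehyde and diethylamine and the Mannich base loses carbon dioxide and the amine to give the exocyclic methylene group, which also removes the unwanted C15 stereocentre.

Step 11
Reactants: 15 α-methylene lactone triol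
Product: 16 C11 aldehyde
Conditions: NaIO4, THF/H2O, 0 °C
Reagents that add atoms: none
Why: Periodate glycol cleavage (Malaprade reaction) of the only 1,2-diol removes C10 as formaldehyde and leaves the C11 aldehyde on the fully substituted C12, which cannot epimerise.

Step 12
Reactants: 16 C11 aldehyde
Product: 17 allylic methyl carbonate
Conditions: ClCO2Me, pyridine, CH2Cl2, 0 °C
Reagents that add atoms: methyl chloroformate, COC(Cl)=O
Why: O-Acylation of the remaining primary allylic alcohol with the chloroformate installs the leaving group for π-allyl formation, the aldehyde being inert under these conditions.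

Step 13
Reactants: 17 allylic methyl carbonate
Product: 18 tert-butyl β-keto ester
Conditions: N2CHCO2t-Bu, SnCl2 (20 mol %), CH2Cl2, rt
Reagents that add atoms: tert-butyl diazoacetate, CC(C)(C)OC(=O)C=[N+]=[N-]
Why: In the Roskamp homologation the Lewis acid activated aldehyde is attacked by the diazo ester and a 1,2-hydride shift with loss of dinitrogen gives the β-keto ester directly, which adds C10 as the future nucleophilic carbon without any base.

Step 14
Reactants: 18 tert-butyl β-keto ester
Product: 19 macrocyclic β-keto ester (both C10 epimers)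
Conditions: Pd2(dba)3·CHCl3 (5 mol %), dppe (12 mol %), THF, 65 °C, slow addition (2 mM)
Reagents that add atoms: none
Why: In this Tsuji–Trost macrocyclisation zerovalent palladium ionises the (E)-allylic carbonate to the syn-π-allyl complex and methoxide, the β-keto ester enolate attacks the less substituted terminus C9 to close the 14-membered carbocycle with the (E)-C7=C8 geometry kept, and reversible conjugate addition of the enolate to the α-methylene lactone should be drained by this irreversible alkylation, C10 forming as both epimers that are erased in step 15.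

Step 15
Reactants: 19 macrocyclic β-keto ester
Product: 21 (3E,7E)-diene keto lactone, via β-keto acid 20 (not isolated)
Conditions: TMSOTf, 2,6-lutidine, CH2Cl2, 0 °C; then H2O, 40 °C
Reagents that add atoms: none
Why: Silyl triflate mediated cleavage of the tert-butyl ester under buffered non-protic conditions and spontaneous decarboxylation of the β-keto acid leave the C11 ketone with C10 as a methylene group, without exposing the 1,5-diene to strong protic acid.

Step 16
Reactants: 21 (3E,7E)-diene keto lactone
Product: 22 (3S,4S,7S,8S)-bis-epoxide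
Conditions: 1,2:4,5-di-O-isopropylidene-β-L-erythro-2,3-hexodiulo-2,6-pyranose (enantiomer of the D-fructose-derived Shi ketone, 60 mol %), KHSO5 (as 2KHSO5·KHSO4·K2SO4), K2CO3, Bu4NHSO4 (cat.), MeCN/CH2(OMe)2/aq. Na2B4O7 buffer, 0 °C
Reagents that add atoms: potassium peroxymonosulfate, [K+].[O-]S(=O)(=O)OO
Why: In the Shi epoxidation (chiral dioxirane, spiro transition state) the D-fructose-derived ketone gives (R,R)-epoxides from (E)-trisubstituted alkenes of this type, so its enantiomer should give the (3S,4S,7S,8S)-bis-epoxide under reagent control, while the electron-poor α-methylene lactone is not attacked.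

Step 17
Reactants: 22 (3S,4S,7S,8S)-bis-epoxide
Product: 24 CNP0266269.2, via epoxonium ion 23 (not isolated)
Conditions: HClO4 (5 mol %), THF/H2O 10:1, 0 °C → rt
Reagents that add atoms: water, O
Why: Protonation of the 3,4-epoxide is answered by the oxygen of the 7,8-epoxide, which attacks the tertiary C4 across the ring with inversion to give the tetrahydrofuran as a bicyclic epoxonium ion, and water then opens this ion at the tertiary C8, again with inversion. The closest known reaction type is the acid-catalysed cascade of 1,5-diepoxides to 2,5-linked tetrahydrofuran diols, including its transannular version in medium-ring diepoxides, and the step mirrors the presumed biogenesis from an 11-oxo-12,16-olide. The tetrahydrofuran (O, C4, C5, C6, C7) is closed by 5-exo attack of one epoxide oxygen on the neighbouring epoxide, the macrocycle and the lactone being untouched. C3 and C7 keep the oxygen atoms and the configurations given by the Shi reagent in step 16, while C4 and C8 are each inverted once, so (3S,4S,7S,8S) becomes (3S,4R,7S,8R) and the 2,5-cis ring follows from the two (E)-alkenes. The step needs the 7,8-oxygen to reach C4 before external water does and needs opening at C8 and not at C7, which should be secured because only this sense of participation is both Markovnikov and five-membered (the reverse sense would need a six-membered transition state), because both ring-opening carbons are tertiary, and because water is kept scarce. If the C11 carbonyl oxygen opens the 7,8-epoxide at C8 first (a known mode of γ,δ-epoxy ketones), the resulting ketal hydrolyses to the 7,8-diol with the same inversion at C8 and its C7 hydroxyl opens the 3,4-epoxide at C4, so both orders converge on the target.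

Compound list
1 | geraniol, (2E)-3,7-dimethylocta-2,6-dien-1-ol | CC(C)=CCC/C(C)=C/CO | starting material
2 | (2S,3S)-2,3-epoxygeraniol, [(2S,3S)-3-methyl-3-(4-methylpent-3-en-1-yl)oxiran-2-yl]methanol | CC(C)=CCC[C@]1(C)O[C@H]1CO | intermediate
3 | [(2S,3S)-3-methyl-3-(4-methylpent-3-en-1-yl)oxiran-2-yl]methyl acetate | CC(C)=CCC[C@]1(C)O[C@H]1COC(C)=O | intermediate
4 | (2E)-5-[(2S,3S)-3-(acetoxymethyl)-2-methyloxiran-2-yl]pent-2-enal | O=C/C=C/CC[C@]1(C)O[C@H]1COC(C)=O | intermediate
5 | dimethyl malonate | COC(=O)CC(=O)OC | starting material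
6 | dimethyl 2-{(3R)-1-[(2S,3S)-3-(acetoxymethyl)-2-methyloxiran-2-yl]-5-oxopentan-3-yl}propanedioate (C1 R) | O=CC[C@H](C(C(=O)OC)C(=O)OC)CC[C@]1(C)O[C@H]1COC(C)=O | intermediate
7 | dimethyl 2-{(3R)-1-[(2S,3S)-3-(acetoxymethyl)-2-methyloxiran-2-yl]-5-hydroxy-6-methylhept-6-en-3-yl}propanedioate (both C3 epimers) | C=C(C)C(O)C[C@H](C(C(=O)OC)C(=O)OC)CC[C@]1(C)O[C@H]1COC(C)=O | intermediate
8 | vinyl ether of 7 at the C3 oxygen (5-ethenyloxy compound) | C=COC(C(C)=C)C[C@H](C(C(=O)OC)C(=O)OC)CC[C@]1(C)O[C@H]1COC(C)=O | intermediate (not isolated)
9 | dimethyl 2-{(3R,5E)-1-[(2S,3S)-3-(acetoxymethyl)-2-methyloxiran-2-yl]-6-methyl-9-oxonon-5-en-3-yl}propanedioate | O=CCC/C(C)=C/C[C@H](C(C(=O)OC)C(=O)OC)CC[C@]1(C)O[C@H]1COC(C)=O | intermediate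
10 | dimethyl 2-{(3R,5E,9E)-1-[(2S,3S)-3-(acetoxymethyl)-2-methyloxiran-2-yl]-6,10-dimethyl-11-oxoundeca-5,9-dien-3-yl}propanedioate | O=C/C(C)=C/CC/C(C)=C/C[C@H](C(C(=O)OC)C(=O)OC)CC[C@]1(C)O[C@H]1COC(C)=O | intermediate
11 | dimethyl 2-{(3R,5E,9E)-1-[(2S,3S)-3-(acetoxymethyl)-2-methyloxiran-2-yl]-11-hydroxy-6,10-dimethylundeca-5,9-dien-3-yl}propanedioate | OC/C(C)=C/CC/C(C)=C/C[C@H](C(C(=O)OC)C(=O)OC)CC[C@]1(C)O[C@H]1COC(C)=O | intermediate
12 | 2-{(3R,5E,9E)-11-hydroxy-1-[(2S,3S)-3-(hydroxymethyl)-2-methyloxiran-2-yl]-6,10-dimethylundeca-5,9-dien-3-yl}propanedioic acid | OC/C(C)=C/CC/C(C)=C/C[C@H](C(C(=O)O)C(=O)O)CC[C@]1(C)O[C@H]1CO | intermediate (not isolated)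
13 | (4R,7R)-7-[(1S)-1,2-dihydroxyethyl]-4-[(2E,6E)-8-hydroxy-3,7-dimethylocta-2,6-dien-1-yl]-7-methyl-2-oxooxepane-3-carboxylic acid (both C15 epimers) | OC(=O)C1C(=O)O[C@@](C)([C@@H](O)CO)CC[C@@H]1C/C=C(\C)CC/C=C(\C)CO | intermediate
14 | 3-[(diethylamino)methyl] derivative of 13 (Mannich base at C15) | CCN(CC)CC1(C(=O)O)C(=O)O[C@@](C)([C@@H](O)CO)CC[C@@H]1C/C=C(\C)CC/C=C(\C)CO | intermediate (not isolated)
15 | (4R,7R)-7-[(1S)-1,2-dihydroxyethyl]-4-[(2E,6E)-8-hydroxy-3,7-dimethylocta-2,6-dien-1-yl]-7-methyl-3-methylideneoxepan-2-one | C=C1C(=O)O[C@@](C)([C@@H](O)CO)CC[C@@H]1C/C=C(\C)CC/C=C(\C)CO | intermediate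
16 | (2R,5R)-5-[(2E,6E)-8-hydroxy-3,7-dimethylocta-2,6-dien-1-yl]-2-methyl-6-methylidene-7-oxooxepane-2-carbaldehyde | C=C1C(=O)O[C@@](C)(C=O)CC[C@@H]1C/C=C(\C)CC/C=C(\C)CO | intermediate
17 | (2E,6E)-8-[(4R,7R)-7-formyl-7-methyl-3-methylidene-2-oxooxepan-4-yl]-2,6-dimethylocta-2,6-dien-1-yl methyl carbonate | C=C1C(=O)O[C@@](C)(C=O)CC[C@@H]1C/C=C(\C)CC/C=C(\C)COC(=O)OC | intermediate
18 | tert-butyl 3-[(2R,5R)-5-{(2E,6E)-8-[(methoxycarbonyl)oxy]-3,7-dimethylocta-2,6-dien-1-yl}-2-methyl-6-methylidene-7-oxooxepan-2-yl]-3-oxopropanoate | C=C1C(=O)O[C@@](C)(C(=O)CC(=O)OC(C)(C)C)CC[C@@H]1C/C=C(\C)CC/C=C(\C)COC(=O)OC | intermediate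
19 | tert-butyl (1R,3E,7E,12R)-11-oxo-16,12-olidocembra-3,7,15(17)-triene-10-carboxylate (both C10 epimers) | C=C1C(=O)O[C@]2(C)CC[C@@H]1C/C=C(\C)CC/C=C(\C)CC(C(=O)OC(C)(C)C)C2=O | intermediate
20 | (1R,3E,7E,12R)-11-oxo-16,12-olidocembra-3,7,15(17)-triene-10-carboxylic acid | C=C1C(=O)O[C@]2(C)CC[C@@H]1C/C=C(\C)CC/C=C(\C)CC(C(=O)O)C2=O | intermediate (not isolated)
21 | (1R,3E,7E,12R)-11-oxocembra-3,7,15(17)-trien-16,12-olide | C=C1C(=O)O[C@]2(C)CC[C@@H]1C/C=C(\C)CC/C=C(\C)CCC2=O | intermediate
22 | (1R,3S,4S,7S,8S,12R)-3,4:7,8-diepoxy-11-oxocembr-15(17)-en-16,12-olide | C=C1C(=O)O[C@]2(C)CC[C@@H]1C[C@@H]3O[C@@]3(C)CC[C@@H]4O[C@@]4(C)CCC2=O | intermediate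
23 | bicyclic epoxonium ion: oxonium oxygen bonded to C4, C7 and C8, free C3 hydroxyl | C=C1C(=O)O[C@]2(C)CC[C@@H]1C[C@H](O)[C@@]1(C)CC[C@@H]3[O+]1[C@@]3(C)CCC2=O | intermediate (not isolated)
24 | CNP0266269.2 (1R,3S,4R,7S,8R,12R) | C=C1C(=O)O[C@]2(C)CC[C@@H]1C[C@H](O)[C@@]1(C)CC[C@H](O1)[C@](C)(O)CCC2=O | target

Total step count: 17. Longest linear sequence: 17 steps, from geraniol.

Steps most likely to fail

Step 17. The cascade may be diverted if external water opens the protonated 3,4-epoxide before the 7,8-oxygen arrives, or if a six-membered ether forms by attack at the wrong terminus. The fallback separates the two events and sets out from bis-epoxide 22. Anhydrous BF3·OEt2 (catalytic), CH2Cl2, −78 °C would first turn the γ,δ-epoxy ketone unit into the 2,7-dioxabicyclo[2.2.1]heptane ketal F1, in which the carbonyl oxygen has opened C8 with inversion and the 3,4-epoxide is kept. Aqueous acetic acid in THF would then hydrolyse the ketal, and the freed C7 hydroxyl would open the 3,4-epoxide at C4 in a hydroxy-epoxide 5-exo cyclisation. This comes back to the route at target 24.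

Step 14. Ring closure may lose out to conjugate addition of the stabilised enolate onto the exocyclic methylene group, to oligomerisation, or to partial loss of the (E)-geometry by isomerisation of the π-allyl complex. The fallback masks the acceptor and sets out from β-keto ester 18. PhSH with catalytic Et3N would add to the methylene group to give the thiophenol adduct F2. The same palladium-catalysed closure would give the macrocyclic sulfide F3, and ester cleavage with decarboxylation as in step 15 would give the sulfide ketone F4. NaIO4 would give the sulfoxide F5, and thermal syn-elimination (PhMe, 110 °C) would restore the methylene group. This comes back to the route at diene 21.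

Step 9. Hydroxide may cause epoxide migration to the terminal position and hydrolysis of the epoxy alcohol during saponification, and the seven-membered closure may be slow enough for elimination at C12 to compete. The fallback avoids hydroxide and sets out from dienol 11. Pig liver esterase at pH 7 would cleave the acetate and one methyl ester to give the malonate half ester F6. Ti(OiPr)4 in CH2Cl2 would close the lactone methyl ester F7 by the same C12 opening, and Me3SnOH (1,2-dichloroethane, 80 °C) would cleave the remaining methyl ester. This comes back to the route at lactone acid 13.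

Further compounds
F1 | step 17 | bicyclic ketal: C11 ketal carbon bonded through oxygen to C7 and C8 (2,7-dioxabicyclo[2.2.1]heptane), 3,4-epoxide intact | C=C1C(=O)O[C@]2(C)CC[C@@H]1C[C@@H]3O[C@@]3(C)CC[C@@H]4O[C@]25O[C@]4(C)CC5
F2 | step 14 | thiophenol adduct of 18 (C15–CH2SPh, both C15 epimers) | c1ccccc1SCC1C(=O)O[C@@](C)(C(=O)CC(=O)OC(C)(C)C)CC[C@@H]1C/C=C(\C)CC/C=C(\C)COC(=O)OC
F3 | step 14 | macrocyclic sulfide β-keto ester (thiophenol adduct of 19) | c1ccccc1SCC1C(=O)O[C@]2(C)CC[C@@H]1C/C=C(\C)CC/C=C(\C)CC(C(=O)OC(C)(C)C)C2=O
F4 | step 14 | macrocyclic sulfide ketone (thiophenol adduct of 21) | c1ccccc1SCC1C(=O)O[C@]2(C)CC[C@@H]1C/C=C(\C)CC/C=C(\C)CCC2=O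
F5 | step 14 | sulfoxide of F4 | O=S(CC1C(=O)O[C@]2(C)CC[C@@H]1C/C=C(\C)CC/C=C(\C)CCC2=O)c1ccccc1
F6 | step 9 | malonate half ester with free epoxy alcohol (monomethyl ester of 12) | OC/C(C)=C/CC/C(C)=C/C[C@H](C(C(=O)O)C(=O)OC)CC[C@]1(C)O[C@H]1CO
F7 | step 9 | methyl ester of lactone acid 13 | COC(=O)C1C(=O)O[C@@](C)([C@@H](O)CO)CC[C@@H]1C/C=C(\C)CC/C=C(\C)CO
A1 | direct plan | (2R)-2-[(2S,5R)-5-ethenyl-5-methyloxolan-2-yl]propane-1,2-diol | C=C[C@@]1(C)CC[C@H](O1)[C@](C)(O)CO
A2 | direct plan | silyl-protected 2-formyl-2-methylcyclohexanone carrying the iodoalkenyl tetrahydrofuran chain | O=C[C@@]1(C)CC[C@@H](CC1=O)C[C@H](O[Si](C)(C)C(C)(C)C)[C@@]2(C)CC[C@H](O2)[C@](C)(O[Si](CC)(CC)CC)/C=C/I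
A3 | direct plan | bridged cyclohexanone: 14-membered carbocycle bridged from C1 to C12 by CH2–C(=O), tris-silyl ether | C1C(=O)[C@]2(C)CC[C@@H]1C[C@H](O[Si](C)(C)C(C)(C)C)[C@@]1(C)CC[C@H](O1)[C@](C)(O[Si](CC)(CC)CC)CCC2O[Si](CC)(CC)CC
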